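**Plan**

- Retrosynthesis: cut the O7–CH3 bond, then C4a–C5 of ring A (Claisen), then C5–C6 (carbomethoxylation), C7–C8 (acylation of the pyranone methyl group), O1–C8a (cyclodehydration), C2–C3 (aroylation of acetylacetone) and the aryl–carboxyl bond.
- Feature used: ring A carries oxygen on C5, C7 and C8a and methoxy on C6 and is fused to pyranone ring C, so C4a is a vinylogous enolate carbon and C5 an acid-level carbon of a folded polyketide chain.
- Forward: ring B is bought as 1,2,3,4-tetramethoxybenzene and carboxylated; a triketone is built and closed to ring C (the 4-pyranone); its methyl group is extended by three carbons; ring A closes last, C4a onto the C5 ester, with ring C intact.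
- Stereochemistry: the target is achiral; the one sp3 stereocentre of the cyclisation precursor is racemic and disappears on aromatisation.
- Finish: one selective O-methylation at O7 leaves the chelated 5-OH free.

Key step: step 6

Assumption: starting materials 1, 2, 5, 9 and 13 are taken as purchasable; 1,3-dicarbonyl compounds are drawn as keto tautomers although largely enolised, and 15 is used as the racemate.

**Route**

Step 1
Reactants: 1 1,2,3,4-tetramethoxybenzene; 2 methyl chloroformate
Product: 4 methyl 2,3,4,5-tetramethoxybenzoate, via aryllithium 3 (not isolated)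
Conditions: n-BuLi (1.2 equiv), TMEDA (1.2 equiv), THF, 0 °C; then cannulated into 2 (3 equiv), THF, −78 °C
Reagents that add atoms: none
Why: Directed ortho-lithiation of the polymethoxyarene (its two free positions are equivalent) followed by C-acylation of the aryllithium with a chloroformate, the inverse addition to excess electrophile suppressing diaryl ketone formation.

Step 2
Reactants: 4 methyl 2,3,4,5-tetramethoxybenzoate; 5 acetylacetone
Product: 7 1-(2,3,4,5-tetramethoxyphenyl)hexane-1,3,5-trione, via acetylacetone dianion 6 (not isolated)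
Conditions: 5 (2.2 equiv), LiN(i-Pr)2 (4.4 equiv), THF, 0 °C; then 4 (1 equiv), 0 °C to rt; then 1 M HCl
Reagents that add atoms: none
Why: Claisen-type aroylation of a 1,3-diketone dianion at its terminal, most basic carbanion; the excess dianion deprotonates the more acidic triketone and should suppress a second aroylation.

Step 3
Reactants: 7 1-(2,3,4,5-tetramethoxyphenyl)hexane-1,3,5-trione
Product: 8 2-methyl-6-(2,3,4,5-tetramethoxyphenyl)-4H-pyran-4-one
Conditions: p-TsOH·H2O (0.1 equiv), toluene, reflux, Dean–Stark
Reagents that add atoms: none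
Why: Acid-catalysed cyclodehydration of a 1,3,5-triketone, in which the enol oxygen of one terminal carbonyl adds to the other (6-exo-trig) and loss of water gives the 4-pyranone, the only six-membered ring this chain can form.

Step 4
Reactants: 8 2-methyl-6-(2,3,4,5-tetramethoxyphenyl)-4H-pyran-4-one; 9 N,2-dimethoxy-N-methylacetamide
Product: 12 2-(3-methoxy-2-oxopropyl)-6-(2,3,4,5-tetramethoxyphenyl)-4H-pyran-4-one, via lateral lithium dienolate 10 (not isolated), via tetrahedral adduct 11 (not isolated)
Conditions: LiN(i-Pr)2 (1.1 equiv), THF, −78 °C; then 9 (1.3 equiv), −78 to −40 °C; then 1 M HCl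
Reagents that add atoms: none
Why: Vinylogous (lateral) deprotonation of the pyranone methyl group gives a dienolate that reacts at the exocyclic carbon and so restores the pyranone, and the Weinreb ketone synthesis stops at the chelated adduct, so neither over-addition nor quenching of the anion by the acidic ketone should occur.

Step 5
Reactants: 12 2-(3-methoxy-2-oxopropyl)-6-(2,3,4,5-tetramethoxyphenyl)-4H-pyran-4-one; 13 dimethyl carbonate
Product: 15 methyl 2-methoxy-3-oxo-4-[4-oxo-6-(2,3,4,5-tetramethoxyphenyl)-4H-pyran-2-yl]butanoate (racemic), via dilithium bis-enolate 14 (not isolated)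
Conditions: LiN(i-Pr)2 (3.2 equiv), THF, −78 to −20 °C; then 13 (3 equiv), −78 to 0 °C; then cold 1 M HCl
Reagents that add atoms: none
Why: Terminal C-acylation of a 1,3-dicarbonyl-type dianion (here its vinylogue) with a dialkyl carbonate, a Claisen carbomethoxylation in which the last-formed carbanion next to the methoxy group is the most nucleophilic site and the third equivalent of base keeps the product as an unreactive dianion until the acidic quench.

Step 6
Reactants: 15 methyl 2-methoxy-3-oxo-4-[4-oxo-6-(2,3,4,5-tetramethoxyphenyl)-4H-pyran-2-yl]butanoate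
Product: 17 5,7-dihydroxy-6-methoxy-2-(2,3,4,5-tetramethoxyphenyl)-4H-chromen-4-one, via Claisen adduct 16 (not isolated)
Conditions: Mg(OMe)2 (4 equiv, commercial solution), MeOH, reflux; then 1 M HCl
Reagents that add atoms: none
Why: Proposed new method: Mg(OMe)2 turns 15 into a chelated magnesium enolate, and proton exchange gives the C8-deprotonated form (flavone numbering), a dienolate running from C8 through C8a and C4a to the C4 oxygen, whose carbon C4a adds to the ester carbonyl C5; loss of methoxide gives trione 16, and two enolisations driven by aromaticity deliver ring A of 17. The closest known reactions are the base- or Mg(OMe)2-promoted Claisen cyclisation of open-chain triketo esters to acylphloroglucinols and the side-chain reactions of 2-methyl-4-pyranone lateral dienolates, but a Claisen acylation at C3 of an intact 4-pyranone has not been shown. Ring A closes in a 6-(enolexo)-exo-trig mode over C4a, C8a, C8, C7, C6 and C5. No stereocentre is created in 17, because the centres at C4a and C6 of 16 vanish on aromatisation. The step needs C-acylation at C4a and a single mode of folding: C8 and the C7 oxygen could reach C5 only through four-membered rings, and since the O1–C2 bond of ring C already exists the isomeric 8-methoxyflavone cannot arise. Chelation of the 1,3-dicarbonyl unit by magnesium should hold C5 near C4a and slow retro-Claisen cleavage by free methoxide.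

Step 7
Reactants: 17 5,7-dihydroxy-6-methoxy-2-(2,3,4,5-tetramethoxyphenyl)-4H-chromen-4-one
Product: 18 agecorynin F, 5-hydroxy-6,7-dimethoxy-2-(2,3,4,5-tetramethoxyphenyl)-4H-chromen-4-one
Conditions: MeI (1.1 equiv), K2CO3 (1.2 equiv), acetone, rt
Reagents that add atoms: iodomethane, CI
Why: Williamson O-methylation under weak base, selective because the 7-OH (para to the carbonyl-bearing C4a) is the more acidic phenol while the 5-OH is held in a hydrogen bond to the C4 carbonyl and reacts far more slowly.

**Compound list**

1 | 1,2,3,4-tetramethoxybenzene | COc1ccc(OC)c(OC)c1OC | starting material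
2 | methyl chloroformate | COC(=O)Cl | starting material
3 | (2,3,4,5-tetramethoxyphenyl)lithium, formed in the flask | [Li]c1cc(OC)c(OC)c(OC)c1OC | intermediate
4 | methyl 2,3,4,5-tetramethoxybenzoate | COC(=O)c1cc(OC)c(OC)c(OC)c1OC | intermediate
5 | acetylacetone (pentane-2,4-dione) | CC(=O)CC(C)=O | starting material
6 | dilithium dianion of pentane-2,4-dione, formed in the flask | [Li+].[Li+].C=C([O-])C=C(C)[O-] | intermediate
7 | 1-(2,3,4,5-tetramethoxyphenyl)hexane-1,3,5-trione | CC(=O)CC(=O)CC(=O)c1cc(OC)c(OC)c(OC)c1OC | intermediate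
8 | 2-methyl-6-(2,3,4,5-tetramethoxyphenyl)-4H-pyran-4-one | Cc1cc(=O)cc(-c2cc(OC)c(OC)c(OC)c2OC)o1 | intermediate
9 | N,2-dimethoxy-N-methylacetamide | COCC(=O)N(C)OC | starting material
10 | lithium 2-methylidene-6-(2,3,4,5-tetramethoxyphenyl)-2H-pyran-4-olate (lateral dienolate of 8), formed in the flask | [Li+].C=C1C=C([O-])C=C(c2cc(OC)c(OC)c(OC)c2OC)O1 | intermediate
11 | lithium 1-methoxy-2-[methoxy(methyl)amino]-3-[4-oxo-6-(2,3,4,5-tetramethoxyphenyl)-4H-pyran-2-yl]propan-2-olate (chelated tetrahedral adduct), formed in the flask | COCC(O[Li])(Cc1cc(=O)cc(-c2cc(OC)c(OC)c(OC)c2OC)o1)N(C)OC | intermediate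
12 | 2-(3-methoxy-2-oxopropyl)-6-(2,3,4,5-tetramethoxyphenyl)-4H-pyran-4-one | COCC(=O)Cc1cc(=O)cc(-c2cc(OC)c(OC)c(OC)c2OC)o1 | intermediate
13 | dimethyl carbonate | COC(=O)OC | starting material
14 | dilithium bis-enolate of 12 (deprotonated at the pyranone-bound CH2 and at the CH2 next to the methoxy group), formed in the flask | [Li+].[Li+].COC=C([O-])C=C1C=C([O-])C=C(c2cc(OC)c(OC)c(OC)c2OC)O1 | intermediate
15 | methyl 2-methoxy-3-oxo-4-[4-oxo-6-(2,3,4,5-tetramethoxyphenyl)-4H-pyran-2-yl]butanoate, racemic | COc1cc(-c2cc(=O)cc(CC(=O)C(OC)C(=O)OC)o2)c(OC)c(OC)c1OC | intermediate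
16 | 6-methoxy-2-(2,3,4,5-tetramethoxyphenyl)-4H-chromene-4,5,7(4aH,6H)-trione, present as its magnesium enolate, stereocentres undefined and transient | COC1C(=O)C=C2OC(c3cc(OC)c(OC)c(OC)c3OC)=CC(=O)C2C1=O | intermediate
17 | 5,7-dihydroxy-6-methoxy-2-(2,3,4,5-tetramethoxyphenyl)-4H-chromen-4-one | COc1cc(-c2cc(=O)c3c(O)c(OC)c(O)cc3o2)c(OC)c(OC)c1OC | intermediate
18 | agecorynin F, 5-hydroxy-6,7-dimethoxy-2-(2,3,4,5-tetramethoxyphenyl)-4H-chromen-4-one | COc1cc(-c2cc(=O)c3c(O)c(OC)c(OC)cc3o2)c(OC)c(OC)c1OC | target

**Step count**

Total steps: 7. Longest linear sequence: 7 steps (1 to 18).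

**Steps most likely to fail**

Step 6 (proposed new method). Methoxide may add to C2 or C8a and open ring C, or cleave the C6–C7 bond in a retro-Claisen reaction, faster than C4a attacks C5; the chelated enolate at C6 may also fail to cyclise at all. The fallback uses the classical diketone route to flavones; it sets out from 4 and returns to the route at 18. The purchased ketone 1-(2-hydroxy-4,5,6-trimethoxyphenyl)ethanone F1 is converted into its dianion with LiN(SiMe3)2 (3.5 equiv) in THF and condensed with ester 4 in a Claisen reaction to give 1-(2-hydroxy-4,5,6-trimethoxyphenyl)-3-(2,3,4,5-tetramethoxyphenyl)propane-1,3-dione F2. Cyclodehydration with H2SO4 in AcOH should give 5,6,7-trimethoxy-2-(2,3,4,5-tetramethoxyphenyl)-4H-chromen-4-one F3. Chelation-directed cleavage of the 5-methyl ether with BCl3 in CH2Cl2 at 0 °C should then give 18.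

Step 5. The second deprotonation may stay incomplete, the product may transfer a proton to unreacted dianion, acylation may take place on oxygen, or the product anion may react further on warming. The fallback builds the keto ester by a decarboxylative Claisen condensation; it sets out from 8 and returns at 15. Dienolate 10, made from 8 as in step 4, is quenched with CO2 and acidified to give [4-oxo-6-(2,3,4,5-tetramethoxyphenyl)-4H-pyran-2-yl]acetic acid F4. Carbonyldiimidazole in THF converts this into the acyl imidazolide 2-[2-(1H-imidazol-1-yl)-2-oxoethyl]-6-(2,3,4,5-tetramethoxyphenyl)-4H-pyran-4-one F5. Separately, purchased dimethyl 2-methoxymalonate F6 is half-saponified with one equivalent of KOH in MeOH to potassium 2,3-dimethoxy-3-oxopropanoate F7. F7 with MgCl2 and Et3N in MeCN is C-acylated by F5 to give 2-methoxy-2-(methoxycarbonyl)-3-oxo-4-[4-oxo-6-(2,3,4,5-tetramethoxyphenyl)-4H-pyran-2-yl]butanoic acid F8, which should lose CO2 on acidic work-up to give 15.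

Step 4. The dienolate may act as a base towards the α-protons of the amide, or add in conjugate fashion to unreacted pyranone, returning 8 or oligomers. The fallback replaces the acylation by an aldol addition and oxidation; it sets out from 8 and returns at 12. Dienolate 10 is added at −78 °C to purchased methoxyacetaldehyde F9 to give racemic 2-(2-hydroxy-3-methoxypropyl)-6-(2,3,4,5-tetramethoxyphenyl)-4H-pyran-4-one F10, and Dess–Martin oxidation in CH2Cl2 should convert this into 12.

**Further compounds**

F1 | step 6 | 1-(2-hydroxy-4,5,6-trimethoxyphenyl)ethanone (purchased) | CC(=O)c1c(O)cc(OC)c(OC)c1OC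
F2 | step 6 | 1-(2-hydroxy-4,5,6-trimethoxyphenyl)-3-(2,3,4,5-tetramethoxyphenyl)propane-1,3-dione | COc1cc(C(=O)CC(=O)c2c(O)cc(OC)c(OC)c2OC)c(OC)c(OC)c1OC
F3 | step 6 | 5,6,7-trimethoxy-2-(2,3,4,5-tetramethoxyphenyl)-4H-chromen-4-one | COc1cc(-c2cc(=O)c3c(OC)c(OC)c(OC)cc3o2)c(OC)c(OC)c1OC
F4 | step 5 | [4-oxo-6-(2,3,4,5-tetramethoxyphenyl)-4H-pyran-2-yl]acetic acid | OC(=O)Cc1cc(=O)cc(-c2cc(OC)c(OC)c(OC)c2OC)o1
F5 | step 5 | 2-[2-(1H-imidazol-1-yl)-2-oxoethyl]-6-(2,3,4,5-tetramethoxyphenyl)-4H-pyran-4-one | O=C(Cc1cc(=O)cc(-c2cc(OC)c(OC)c(OC)c2OC)o1)n1ccnc1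
F6 | step 5 | dimethyl 2-methoxymalonate (purchased) | COC(C(=O)OC)C(=O)OC
F7 | step 5 | potassium 2,3-dimethoxy-3-oxopropanoate | [K+].COC(C([O-])=O)C(=O)OC
F8 | step 5 | 2-methoxy-2-(methoxycarbonyl)-3-oxo-4-[4-oxo-6-(2,3,4,5-tetramethoxyphenyl)-4H-pyran-2-yl]butanoic acid | COC(=O)C(OC)(C(=O)O)C(=O)Cc1cc(=O)cc(-c2cc(OC)c(OC)c(OC)c2OC)o1
F9 | step 4 | methoxyacetaldehyde (purchased) | COCC=O
F10 | step 4 | 2-(2-hydroxy-3-methoxypropyl)-6-(2,3,4,5-tetramethoxyphenyl)-4H-pyran-4-one, racemic | COCC(O)Cc1cc(=O)cc(-c2cc(OC)c(OC)c(OC)c2OC)o1
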